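## Retrosynthetic overview

1. Labels: C1 = quaternary fusion carbon (Me); C2, C3 = CH2 groups of the five-membered ring; C4 = i-Pr carbinol; C5 = fusion CH; C6 = acyloxy carbon; C7=C8(Me)–C9(=O) = enone; C10 = CH2 between C9 and C1.
2. Feature exploited: in the seven-membered ring (C1, C5–C10) the chain O=C9–C10–C1 ends at the fusion bond, so a C5=C6 alkene makes it a γ,δ-unsaturated ketone. Its Claisen antecedent holds the C9 oxygen on C6, the carbon that is oxygenated in the target, and the C6 configuration can therefore be relayed to the quaternary C1.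
3. Endgame disconnections: O6–acyl (esterification); C6–H (hydride delivered by the C4 hydroxyl to a C6/C9 enedione); C4–i-Pr (organocerium on a C4 ketone); H5/O6 (syn hydroboration of C5=C6).
4. Key disconnection: C1–C10, retro-[3,3] to a 2-methyleneoxolane (O, C6, C7, C8, C9) with the ketal-protected cyclopentenyl group on C6. This comes from the γ-lactone by methylenation, and the lactone from a γ-keto ester (C5–C6 by vinyllithium addition, C6 by CBS reduction).
5. Ring order: five-membered carbocycle (purchased) → oxolane (lactonisation) → seven-membered carbocycle (ring enlargement that consumes the oxolane).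

Key step: step 8

Remark: C8 (from step 4 on) and C9 (steps 9–13) are carried as epimer mixtures and left undefined in the SMILES, because both become sp2 in step 14. Racemic commercial 5 is therefore sufficient.

## Route

Step 1
Reactants: 1 3-methylcyclopent-2-en-1-one
Product: 3 2-bromo-3-methylcyclopent-2-en-1-one, via dibromide 2 (not isolated)
Conditions: Br2, CH2Cl2, 0 °C; then Et3N, 0 °C to rt
Reagents that add atoms: bromine, BrBr
Why: Bromination–dehydrobromination: bromine adds across the enone and triethylamine removes the acidic α-hydrogen of the dibromide with loss of the β-bromide, which leaves the halogen on the α-carbon, the future C5.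

Step 2
Reactants: 3 2-bromo-3-methylcyclopent-2-en-1-one
Product: 4 6-bromo-7-methyl-1,4-dioxaspiro[4.4]non-6-ene
Conditions: ethylene glycol, p-TsOH (cat.), benzene, Dean–Stark, reflux
Reagents that add atoms: ethylene glycol, OCCO
Why: Acid-catalysed ketalisation driven by azeotropic removal of water; the vinylic bromine holds the alkene in its tetrasubstituted position, so the deconjugated isomer common with simple enones is not expected.

Step 3
Reactants: 5 ethyl 2-methylpent-4-enoate (racemic)
Product: 7 ethyl 2-methyl-4-oxobutanoate (racemic), via ozonide 6 (not isolated)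
Conditions: O3, CH2Cl2, −78 °C; then Me2S, −78 °C to rt
Reagents that add atoms: ozone, [O-][O+]=O
Why: Ozonolysis with reductive work-up cleaves the terminal alkene to the aldehyde (future C6) and leaves the ester (future C9) untouched.

Step 4
Reactants: 4 6-bromo-7-methyl-1,4-dioxaspiro[4.4]non-6-ene; 7 ethyl 2-methyl-4-oxobutanoate
Product: 9 ethyl 4-hydroxy-2-methyl-4-(7-methyl-1,4-dioxaspiro[4.4]non-6-en-6-yl)butanoate (all stereoisomers), via vinyllithium 8 (not isolated)
Conditions: n-BuLi, THF, −78 °C; then 7, −78 °C; AcOH quench at −78 °C; crude product used at once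
Reagents that add atoms: none
Why: Bromine–lithium exchange gives an α-keto vinyl anion equivalent whose 1,2-addition to the aldehyde is far faster at −78 °C than attack on the α-branched ester, the cold acidic quench keeps the alkoxide from lactonising, and no stereocontrol is needed because C6 is oxidised next.

Step 5
Reactants: 9 hydroxy ester
Product: 10 ethyl 2-methyl-4-(7-methyl-1,4-dioxaspiro[4.4]non-6-en-6-yl)-4-oxobutanoate (racemic at C8)
Conditions: Dess–Martin periodinane, NaHCO3, CH2Cl2, 0 °C to rt
Reagents that add atoms: none
Why: Dess–Martin oxidation under bicarbonate buffer converts the hindered allylic alcohol into the ketone under non-acidic conditions that spare the ketal.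

Step 6
Reactants: 10 γ-keto ester
Product: 12 (5S)-3-methyl-5-(7-methyl-1,4-dioxaspiro[4.4]non-6-en-6-yl)oxolan-2-one (C8 epimers), via hydroxy ester 11 (not isolated)
Conditions: (R)-Me-CBS (0.2 equiv), BH3·SMe2, THF, −20 °C; MeOH, concentrate; then KOt-Bu (0.2 equiv), THF, 0 °C to rt
Reagents that add atoms: none
Why: Corey–Bakshi–Shibata reduction in which the doubly flanked cyclopentenyl group is the large and the CH2 chain the small substituent, so the (R)-oxazaborolidine should give the (6S)-carbinol, whose alkoxide then closes the γ-lactone by 5-exo-trig transesterification without touching the C6–O bond.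

Step 7
Reactants: 12 (5S)-lactone
Product: 13 6-[(2S)-4-methyl-5-methylideneoxolan-2-yl]-7-methyl-1,4-dioxaspiro[4.4]non-6-ene (C8 epimers)
Conditions: Cp2TiMe2 (2.5 equiv), toluene, 70 °C, dark; pentane, filtration through Et3N-deactivated basic alumina
Reagents that add atoms: dimethyltitanocene (Petasis reagent), [CH3-].[CH3-].c1cc[cH-]c1.c1cc[cH-]c1.[Ti+4]
Why: Petasis methylenation: thermally generated Cp2Ti=CH2 exchanges the lactone oxygen for CH2 by [2+2] addition and cycloreversion, the reagent is neither acidic nor basic enough to harm the ketal or C6, and 70 °C should be too low for the sigmatropic shift.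

Step 8
Reactants: 13 (S)-2-methyleneoxolane
Product: 14 (1R)-4,4-(ethylenedioxy)-1,8-dimethylbicyclo[5.3.0]dec-5-en-9-one (route numbering; C8 epimers)
Conditions: toluene (0.02 M, degassed), i-Pr2NEt (5 mol %), base-washed sealed tube, 175–185 °C
Reagents that add atoms: none
Why: A concerted, suprafacial [3,3]-sigmatropic (Claisen) shift of the allyl vinyl ether C10=C9–O–C6–C5=C1 forms C1–C10 while C6–O breaks, so C9 becomes the ketone and the alkene moves to C5=C6. The closest known reaction type is the thermal ring enlargement of 2-methylene-5-vinyltetrahydrofurans to cyclohept-4-enones; the fully substituted terminus C1 goes beyond those cases, although acyclic Claisen shifts build quaternary carbons at such termini routinely. The seven-membered carbocycle (C1, C5–C10) closes by intramolecular C–C bond formation between the exocyclic methylene carbon and C1 through a boat-like transition state, the only one the C7–C8 tether allows, and the oxolane opens in the same event. C1 is the only new stereocentre: C10 must bond to the alkene face from which the C6 oxygen departs, and a seven-membered ring can hold only a cis C5=C6 bond (C7 syn to C1), so a single rotamer about C5–C6 is productive and (6S) is translated into (1R). The step needs chemoselectivity for the sigmatropic path over drift of the exocyclic double bond to C8=C9 and over C6–O heterolysis; both side reactions are acid-promoted, so the non-polar medium, amine buffer and base-washed glass secure it, and the new C=O bond makes the shift irreversible. The cost is allylic strain between C7 and the C1 methyl in the reactive rotamer, which is why a high temperature is planned.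

Step 9
Reactants: 14 (1R)-cycloheptenone ketal
Product: 16 (1R,5S,6S)-4,4-(ethylenedioxy)-1,8-dimethylbicyclo[5.3.0]decane-6,9-diol (trans-fused; C8/C9 epimers), via organoborane 15 (not isolated)
Conditions: BH3·THF (4 equiv), THF, 0 °C to rt; then NaOH (3 M), H2O2 (30 %), 0 °C to rt
Reagents that add atoms: hydrogen peroxide, OO
Why: Hydroboration–oxidation: boron goes to the less substituted C6 and hydrogen to C5 in a syn four-centre addition on the face opposite the quasi-axial C1 methyl (the other face carries only ring hydrogens), which sets the trans fusion (5S) and, after oxidation with retention, the 6S carbinol, while the C9 ketone is reduced and thereby masked.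

Step 10
Reactants: 16 6,9-diol
Product: 17 6,9-bis(tert-butyldimethylsilyl) ether of 16
Conditions: TBSOTf (3 equiv), 2,6-lutidine, CH2Cl2, 0 °C to rt
Reagents that add atoms: tert-butyldimethylsilyl triflate, CC(C)(C)[Si](C)(C)OS(=O)(=O)C(F)(F)F
Why: Silyl triflate/lutidine silylation is strong enough for the crowded C6 hydroxyl and masks both carbinols alike, so they need not be told apart.

Step 11
Reactants: 17 bis-silyl ether ketal
Product: 18 (1R,5S,6S)-6,9-bis(tert-butyldimethylsilyloxy)-1,8-dimethylbicyclo[5.3.0]decan-4-one
Conditions: PPTS (0.3 equiv), acetone/H2O 9:1, 55 °C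
Reagents that add atoms: water, O
Why: Mild acid-catalysed ketal hydrolysis; secondary TBS ethers survive PPTS, and so weak an acid should neither enolise C5 nor expel the β-silyloxy group.

Step 12
Reactants: 18 C4 ketone; 19 isopropylmagnesium chloride
Product: 20 (1R,4R,5S,6S)-6,9-bis(tert-butyldimethylsilyloxy)-4-isopropyl-1,8-dimethylbicyclo[5.3.0]decan-4-ol (OH cis to the C1 methyl)
Conditions: anhydrous CeCl3 (4 equiv), i-PrMgCl (4 equiv), THF, −78 °C; then 18, −78 to 0 °C; aqueous work-up
Reagents that add atoms: isopropylmagnesium chloride (19), CC(C)[Mg]Cl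
Why: Organocerium 1,2-addition suppresses enolisation and β-hydride reduction of the hindered cyclopentanone, and the nucleophile should enter beside the small H5 on the face opposite the C1 methyl, which places the C4 hydroxyl cis to that methyl (4R).

Step 13
Reactants: 20 bis-silyl ether carbinol
Product: 21 (1R,4R,5S,6S)-4-isopropyl-1,8-dimethylbicyclo[5.3.0]decane-4,6,9-triol
Conditions: TBAF (5 equiv), THF, 50 °C
Reagents that add atoms: none
Why: Fluoride-induced cleavage of both silyl ethers; no carbonyl group is present at this stage, so the basic fluoride has nothing to enolise or eliminate.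

Step 14
Reactants: 21 triol
Product: 23 (1R,4R,5R)-4-hydroxy-4-isopropyl-1,8-dimethylbicyclo[5.3.0]dec-7-ene-6,9-dione, via saturated 6,9-dione 22 (not isolated)
Conditions: IBX (5 equiv), DMSO, 25 °C; then 70 °C
Reagents that add atoms: none
Why: IBX oxidises both secondary carbinols at room temperature and on warming dehydrogenates the 1,4-diketone through its enol (IBX dehydrogenation); C7–C8 is the only α,β pair with hydrogen on both carbons, because C10 and C5 adjoin the fully substituted C1 and C4, and all C8/C9 epimers converge here.

Step 15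
Reactants: 23 enedione
Product: 24 lancerodiol (1R,4R,5S,6S)-4,6-dihydroxy-4-isopropyl-1,8-dimethylbicyclo[5.3.0]dec-7-en-9-one
Conditions: Me4NBH(OAc)3 (5 equiv), MeCN/AcOH 1:1, −20 to 0 °C
Reagents that add atoms: none
Why: Hydroxyl-directed Evans–Saksena reduction: the C4 hydroxyl displaces an acetate on boron and the hydride is passed through a six-membered transition state to the face of C6=O that carries this hydroxyl and the C1 methyl, so O6 ends up on the opposite face, syn to H5 (6S), while the free reagent is too weak to reduce the C9 carbonyl.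

Step 16
Reactants: 25 4-hydroxybenzoic acid
Product: 27 4-(tert-butyldimethylsilyloxy)benzoic acid, via silyl ester 26 (not isolated)
Conditions: TBSCl (2.3 equiv), imidazole, DMF, rt; then AcOH/THF/H2O 3:1:1, rt
Reagents that add atoms: tert-butyldimethylsilyl chloride, CC(C)(C)[Si](C)(C)Cl
Why: Exhaustive silylation followed by selective solvolysis of the much more labile silyl ester leaves only the phenol protected.

Step 17
Reactants: 24 lancerodiol; 27 4-(tert-butyldimethylsilyloxy)benzoic acid
Product: 28 lancerodiol 6-O-[4-(tert-butyldimethylsilyloxy)benzoate]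
Conditions: DCC, DMAP, CH2Cl2, rt to 40 °C
Reagents that add atoms: none
Why: Steglich esterification acylates the secondary allylic C6 hydroxyl, the tertiary C4 hydroxyl is too hindered to compete, and C6 keeps its configuration because its C–O bond is not touched.

Step 18
Reactants: 28 silyl-protected ester
Product: 29 lancerodiol p-hydroxybenzoate
Conditions: TBAF, AcOH (1:1), THF, 0 °C
Reagents that add atoms: none
Why: Buffered fluoride desilylation cleaves the aryl silyl ether quickly, and the acetic acid keeps the medium near neutral so that the ester and the γ-acyloxy enone survive.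

## Compound list

1 | 3-methylcyclopent-2-en-1-one | CC1=CC(=O)CC1 | starting material
2 | 2,3-dibromo-3-methylcyclopentan-1-one | CC1(Br)CCC(=O)C1Br | intermediate
3 | 2-bromo-3-methylcyclopent-2-en-1-one | CC1=C(Br)C(=O)CC1 | intermediate
4 | 6-bromo-7-methyl-1,4-dioxaspiro[4.4]non-6-ene | CC1=C(Br)C2(CC1)OCCO2 | intermediate
5 | ethyl 2-methylpent-4-enoate (racemic) | C=CCC(C)C(=O)OCC | starting material
6 | ethyl 2-methyl-3-(1,2,4-trioxolan-3-yl)propanoate (ozonide) | CCOC(=O)C(C)CC1OCOO1 | intermediate
7 | ethyl 2-methyl-4-oxobutanoate (racemic) | CCOC(=O)C(C)CC=O | intermediate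
8 | (7-methyl-1,4-dioxaspiro[4.4]non-6-en-6-yl)lithium | [Li]C1=C(C)CCC12OCCO2 | intermediate
9 | ethyl 4-hydroxy-2-methyl-4-(7-methyl-1,4-dioxaspiro[4.4]non-6-en-6-yl)butanoate (all stereoisomers) | CCOC(=O)C(C)CC(O)C1=C(C)CCC12OCCO2 | intermediate
10 | ethyl 2-methyl-4-(7-methyl-1,4-dioxaspiro[4.4]non-6-en-6-yl)-4-oxobutanoate | CCOC(=O)C(C)CC(=O)C1=C(C)CCC12OCCO2 | intermediate
11 | ethyl (4S)-4-hydroxy-2-methyl-4-(7-methyl-1,4-dioxaspiro[4.4]non-6-en-6-yl)butanoate | CCOC(=O)C(C)C[C@H](O)C1=C(C)CCC12OCCO2 | intermediate
12 | (5S)-3-methyl-5-(7-methyl-1,4-dioxaspiro[4.4]non-6-en-6-yl)oxolan-2-one | O=C1O[C@@H](CC1C)C2=C(C)CCC23OCCO3 | intermediate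
13 | 6-[(2S)-4-methyl-5-methylideneoxolan-2-yl]-7-methyl-1,4-dioxaspiro[4.4]non-6-ene | C=C1O[C@@H](CC1C)C2=C(C)CCC23OCCO3 | intermediate
14 | (1R)-4,4-(ethylenedioxy)-1,8-dimethylbicyclo[5.3.0]dec-5-en-9-one (route numbering) | CC1CC=C2C3(OCCO3)CC[C@]2(C)CC1=O | intermediate
15 | C6-boryl, C9-boryloxy adduct of 14 (H5 and B6 syn, anti to the C1 methyl) | CC1C[C@H](B)[C@@H]2[C@](C)(CCC23OCCO3)CC1OB | intermediate
16 | (1R,5S,6S)-4,4-(ethylenedioxy)-1,8-dimethylbicyclo[5.3.0]decane-6,9-diol | CC1C[C@H](O)[C@@H]2[C@](C)(CCC23OCCO3)CC1O | intermediate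
17 | 6,9-bis(tert-butyldimethylsilyl) ether of 16 | CC1C[C@H](O[Si](C)(C)C(C)(C)C)[C@@H]2[C@](C)(CCC23OCCO3)CC1O[Si](C)(C)C(C)(C)C | intermediate
18 | (1R,5S,6S)-6,9-bis(tert-butyldimethylsilyloxy)-1,8-dimethylbicyclo[5.3.0]decan-4-one | CC1C[C@H](O[Si](C)(C)C(C)(C)C)[C@@H]2[C@](C)(CCC2=O)CC1O[Si](C)(C)C(C)(C)C | intermediate
19 | isopropylmagnesium chloride | CC(C)[Mg]Cl | starting material
20 | (1R,4R,5S,6S)-6,9-bis(tert-butyldimethylsilyloxy)-4-isopropyl-1,8-dimethylbicyclo[5.3.0]decan-4-ol | CC1C[C@H](O[Si](C)(C)C(C)(C)C)[C@@H]2[C@](C)(CC[C@@]2(O)C(C)C)CC1O[Si](C)(C)C(C)(C)C | intermediate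
21 | (1R,4R,5S,6S)-4-isopropyl-1,8-dimethylbicyclo[5.3.0]decane-4,6,9-triol | CC1C[C@H](O)[C@@H]2[C@](C)(CC[C@@]2(O)C(C)C)CC1O | intermediate
22 | (1R,4R,5R)-4-hydroxy-4-isopropyl-1,8-dimethylbicyclo[5.3.0]decane-6,9-dione | CC1CC(=O)[C@@H]2[C@](C)(CC[C@@]2(O)C(C)C)CC1=O | intermediate
23 | (1R,4R,5R)-4-hydroxy-4-isopropyl-1,8-dimethylbicyclo[5.3.0]dec-7-ene-6,9-dione | CC1=CC(=O)[C@@H]2[C@](C)(CC[C@@]2(O)C(C)C)CC1=O | intermediate
24 | lancerodiol, (1R,4R,5S,6S)-4,6-dihydroxy-4-isopropyl-1,8-dimethylbicyclo[5.3.0]dec-7-en-9-one | CC1=C[C@H](O)[C@@H]2[C@](C)(CC[C@@]2(O)C(C)C)CC1=O | intermediate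
25 | 4-hydroxybenzoic acid | OC(=O)c1ccc(O)cc1 | starting material
26 | tert-butyldimethylsilyl 4-(tert-butyldimethylsilyloxy)benzoate | CC(C)(C)[Si](C)(C)OC(=O)c1ccc(O[Si](C)(C)C(C)(C)C)cc1 | intermediate
27 | 4-(tert-butyldimethylsilyloxy)benzoic acid | OC(=O)c1ccc(O[Si](C)(C)C(C)(C)C)cc1 | intermediate
28 | lancerodiol 6-O-[4-(tert-butyldimethylsilyloxy)benzoate] | CC1=C[C@H](OC(=O)c2ccc(O[Si](C)(C)C(C)(C)C)cc2)[C@@H]2[C@](C)(CC[C@@]2(O)C(C)C)CC1=O | intermediate
29 | lancerodiol p-hydroxybenzoate | CC1=C[C@H](OC(=O)c2ccc(O)cc2)[C@@H]2[C@](C)(CC[C@@]2(O)C(C)C)CC1=O | target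

## Totals

Total step count: 18.
Longest linear sequence: 16 steps (1, 2, 4–15, 17, 18).

## Steps most likely to fail

**Step 8.** The shift is slowed by allylic strain between C7 and the C1 methyl and by the crowded terminus. Drift of the exocyclic double bond into the oxolane ring, or heterolysis of the allylic C6–O bond, may therefore overtake it.

The fallback sets out from 12 and comes back at 14. It reshapes the precursor instead of changing the heating.
- The lithium enolate of tert-butyl acetate (LDA, THF, −78 °C) is added to lactone 12. This gives the hydroxy β-keto ester F1, which is in equilibrium with its cyclic hemiketal.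
- Cyclodehydration (PPTS cat., molecular sieves, CH2Cl2) converts it into the oxolan-2-ylideneacetate F2.
- In this vinylogous carbonate, conjugation with the ester holds the exocyclic double bond in place. It cannot move to C8=C9, it is far less acid-sensitive, and it tolerates long heating at 190–200 °C in o-dichlorobenzene.
- The [3,3] shift of β-(allyloxy)acrylates is known chemistry and obeys the same stereochemical constraints. It gives the C10-carboxylated β-keto ester F3, which at that temperature sheds its tert-butyl ester by elimination and decarboxylation and becomes 14.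

**Step 9.** Borane may add from the face that bears the C1 methyl, which would give the cis ring fusion. The crowded alkene may also react so slowly that the ketal suffers.

The fallback sets out from 14 and comes back at 16. It inverts the stereochemical logic instead of tuning the borane.
- A peracid that follows the same facial bias (m-CPBA, NaHCO3, CH2Cl2, 0 °C) gives the 5,6-epoxide syn to the C1 methyl F4.
- A Meinwald rearrangement (catalytic Bi(OTf)3 or InCl3, CH2Cl2) opens it at the tertiary C5. The C6 hydrogen shifts to C5 on the face opposite the departing oxygen, which gives the trans-fused 6,9-dione ketal F5.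
- Single-electron reduction under thermodynamic control (SmI2, H2O, Et3N, THF) converts both ketones into the equatorial carbinols. The one at C6 is that of 16.

**Step 14.** In hot DMSO the β-hydroxy ketone unit C4(OH)–C5–C6(=O) may lose water towards C4=C5 or cleave by retro-aldol reaction. C5 may also epimerise through the enol.

The fallback sets out from 21 and comes back at 28. It avoids the enedione by changing the order of events.
- Dess–Martin periodinane at room temperature stops at the saturated dione 22, which is isolated.
- The acetoxyborohydride reduction of step 15, now applied to a plain β-hydroxy ketone beside an isolated ketone, gives the saturated 4,6-dihydroxy-9-ketone F6.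
- Steglich esterification with 27 gives the saturated 6-O-aroyl ketone F7, which no longer contains a β-hydroxy ketone.
- Only then is C7=C8 introduced by IBX dehydrogenation of the C9 ketone (DMSO, 75 °C). It can proceed only towards C8–C7 because C10 adjoins the quaternary C1, and it gives 28.

## Further compounds

F1 | step 8 | tert-butyl (6S)-6-hydroxy-4-methyl-6-(7-methyl-1,4-dioxaspiro[4.4]non-6-en-6-yl)-3-oxohexanoate | CC(C[C@H](O)C1=C(C)CCC12OCCO2)C(=O)CC(=O)OC(C)(C)C
F2 | step 8 | tert-butyl 2-[(5S)-3-methyl-5-(7-methyl-1,4-dioxaspiro[4.4]non-6-en-6-yl)oxolan-2-ylidene]acetate | CC(C)(C)OC(=O)C=C1O[C@@H](CC1C)C2=C(C)CCC23OCCO3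
F3 | step 8 | tert-butyl ester of the C10-carboxylic acid of 14 (β-keto ester) | CC1CC=C2C3(OCCO3)CC[C@]2(C)C(C(=O)OC(C)(C)C)C1=O
F4 | step 9 | 5,6-epoxide of 14, oxygen syn to the C1 methyl | CC1C[C@H]2O[C@]23C4(OCCO4)CC[C@]3(C)CC1=O
F5 | step 9 | (1R,5S)-4,4-(ethylenedioxy)-1,8-dimethylbicyclo[5.3.0]decane-6,9-dione (trans-fused) | CC1CC(=O)[C@@H]2[C@](C)(CCC23OCCO3)CC1=O
F6 | step 14 | (1R,4R,5S,6S)-4,6-dihydroxy-4-isopropyl-1,8-dimethylbicyclo[5.3.0]decan-9-one | CC1C[C@H](O)[C@@H]2[C@](C)(CC[C@@]2(O)C(C)C)CC1=O
F7 | step 14 | 6-O-[4-(tert-butyldimethylsilyloxy)benzoate] of F6 | CC1C[C@H](OC(=O)c2ccc(O[Si](C)(C)C(C)(C)C)cc2)[C@@H]2[C@](C)(CC[C@@]2(O)C(C)C)CC1=O
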